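At 30.0 min the south run shows 7% left-handed substrate against 37% right-handed substrate, as fractions of the two charged together, so less of the left-handed substrate is read as left than of its mirror image.

in all of them: left-handed substrate 0.064 M; right-handed substrate 0.064 M; gas 4.5 mM (held); free catalyst 1.9 mM
- south: the very flask that is asked about, followed so far
- flask: time 2.5 h

south run (percent of the left-handed substrate and right-handed substrate together charged)

| time / min | right-handed substrate / % | left-handed substrate / % |
|---|---|---|
| 5.00 | 48 | 36 |
| 15.0 | 44 | 23 |
| 30.0 | 37 | 7 |
| 40.0 | 34 | 1 |
| 60.0 | 25 | 2 |

(scatter of a reading: 2 percentage points)

- free catalyst is single-handed; left-handed substrate and right-handed substrate are mirror images of each other, charged as a racemate, each of them at the stated concentration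
- at the start none of the gas is in solution

1. whether the excess of right-handed substrate over left-handed substrate among what is left of the two reaches 90% by 2.5 h (no / yes)
2. the highest excess of right-handed substrate over left-handed substrate among what is left of the two up to 2.5 h

The late readings seem to answer directly, but at 60.0 min they give an excess of 85.2%, from a left-handed reading of 2% with a scatter of 2 percentage points, so that end is poorly read. The early end serves better. The selectivity factor, the logarithmic fall of the left-handed substrate from its charge of 0.5 over that of the right-handed substrate, reads 6.53 at 30.0 min. The left-handed share of its charge is then the right-handed share raised to that power, which joins the two ends: right-handed substrate stands at 29.4% when the excess reaches 90%. This is the threshold remainder, the right-handed fraction left at the wanted excess.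

One objection is that the factor drifts, since 15.0 min reads 6.07, but the threshold then moves only to 28.0%. Another is that the right-handed substrate might stall above the threshold, but its reading of 25% at 60.0 min already lies below it. This reckoning therefore says yes, and puts the excess at 95.8% at 60.0 min, still a figure for that moment and not for the end.

The forecast says yes, with a top of 99% (range 93% to 100%), higher than this reckoning's figure, and adds: “The only limit would be slow racemisation”.

The flask gives yes and a top of >99.9%, reaching 90% at 0.870 h with 27.6% right-handed substrate left, against the threshold remainder of 29.4%.

    free catalyst + left-handed substrate ⇌ catalyst intermediate A (K = 37.0 M⁻¹, k = 370 M⁻¹ min⁻¹)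
    coupling partner + catalyst intermediate A → free catalyst + left-handed product (k = 810 M⁻¹ min⁻¹)
    free catalyst + right-handed substrate ⇌ catalyst intermediate B (K = 10.0 M⁻¹, k = 200 M⁻¹ min⁻¹)
    coupling partner + catalyst intermediate B → free catalyst + right-handed product (k = 400 M⁻¹ min⁻¹)
    free catalyst ⇌ dormant form (K = 0.840, k = 0.110 min⁻¹)
    gas ⇌ coupling partner, rate k6*(csat - [coupling partner]) (kL = 7.30 min⁻¹)
    2 coupling partner → self-condensation product (k = 1.90 M⁻¹ min⁻¹)

At 0.414 h in the flask catalyst intermediate B falls back 12 times faster than it goes on, and the half-life of free catalyst by the forward rate of its binding of right-handed substrate, that step alone, is 0.069 min, far shorter than 0.870 h. At 2.50 h the flask holds 0% left-handed and 6.12% right-handed substrate. With half the left-handed charge, the threshold rises to 66.6% of the right-handed charge, and that run ends at >99.9%.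

Readings and results are simulated for an exercise, and the scatter is random.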